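A direct plan would build the isoflavone through a 2‑hydroxydeoxybenzoin: a ring A benzaldehyde A1 (allyl ether on the future O1, two methoxymethyl ethers, silyl‑capped side chain; about eight linear steps) would take up the lithium enolate of a ring B allyl arylacetate A2 in an aldol addition to give the β‑hydroxy allyl ester A3. Oxidation and deallylation with decarboxylation would give the deoxybenzoin A4, a formamide acetal would add C2 and close ring C to give the protected isoflavone A5, and methanolic mineral acid would remove four acetals and the silyl ether.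
Its weakest steps would be:
- the fragment union: aldol addition, oxidation and deallylative decarboxylation would spend three operations, two allyl groups and a silyl ether on one C–C bond, and would make two stereocentres only to erase them;
- the run‑up to A1: eight linear steps, mostly benzyl, acetal, allyl and silyl traffic, whose main purpose is to decide which phloroglucinol oxygen becomes O1 (6‑ versus 8‑alkyl);
- the last step: mineral acid on a product whose prenyl group and tertiary alcohol each sit between two phenols, where both can close to chromans.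

**Retrosynthetic overview**
- Ring C is cut at O1–C8a and C4–C4a. An aryne across C4a–C8a of ring A takes up, in one operation, the enol oxygen (O1) and the ester carbon (C4) of a ring B 2‑aryl‑3‑hydroxyacrylate. The acetal oxygen on C5, beside the triple bond, sends O1 to C8a and the acyl carbon to C4a, so the 6‑alkyl pattern follows from aryne polarity, not from oxygen differentiation.
- The C2–C3(ring B)–C4 unit comes in one step from the ring B aldehyde and ethyl diazoacetate by a 1,2‑aryl shift from the future C2 to the future C3, the migration that isoflavone biosynthesis uses.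
- Rings A and B share the motif "C5 chain between two oxygens" (O5–C6–O7 and O2'–C3'–O4'), so both fragments branch from one 2‑prenylresorcinol bis‑acetal 3. Ring A then needs only alkene hydration, C–H oxidation para to the chain and conversion into the ortho‑silylaryl triflate.
- Ring order: both benzene rings come from one bought resorcinol ether, and ring C closes in the same step that joins the halves. There is no open‑chain diaryl intermediate and no stereocentre. The four acetals are the only phenol protecting groups, and they leave by a buffered aprotic exchange instead of mineral acid.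

Key step: step 8

Remark: 1,3‑bis(methoxymethoxy)benzene 1 is taken as a purchasable compound; otherwise it is one step from resorcinol. Compound 13 is drawn as its hydrogen‑bonded Z‑enol, a mobile tautomer of the α‑formyl ester.

**Common intermediate and fragment A (ring A aryne precursor)**

Step 1
Reactants: 1 1,3-bis(methoxymethoxy)benzene
Product: 3 1,3-bis(methoxymethoxy)-2-(3-methylbut-2-enyl)benzene, via [2,6-bis(methoxymethoxy)phenyl]lithium 2 (not isolated)
Conditions: n-BuLi (1.15 equiv), THF, 0 °C to rt, 1.5 h; prenyl bromide (1.3 equiv), −78 °C to rt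
Reagents that add atoms: prenyl bromide (1-bromo-3-methylbut-2-ene) CC(C)=CCBr
Why: Directed ortho-metalation removes the proton between the two chelating acetal oxygens, and the aryllithium is alkylated at the primary carbon of prenyl bromide (SN2); no stereocentre is formed.

Step 2
Reactants: 3 1,3-bis(methoxymethoxy)-2-(3-methylbut-2-enyl)benzene
Product: 4 4-[2,6-bis(methoxymethoxy)phenyl]-2-methylbutan-2-ol
Conditions: Co(acac)2 (20 mol%), PhSiH3 (2 equiv), O2 (1 atm), THF, rt
Reagents that add atoms: dioxygen O=O
Why: Mukaiyama hydration: hydrogen atom transfer from a cobalt hydride to the trisubstituted alkene gives the tertiary radical, which is trapped by O2 and reduced to the Markovnikov tertiary alcohol, while the aryl acetals are inert and the new carbinol carbon (two methyl groups) is not a stereocentre.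

Step 3
Reactants: 4 4-[2,6-bis(methoxymethoxy)phenyl]-2-methylbutan-2-ol
Product: 6 4-(3-hydroxy-3-methylbutyl)-3,5-bis(methoxymethoxy)phenol, via pinacol arylboronate 5 (not isolated)
Conditions: [Ir(cod)(OMe)]2 (1.5 mol%), 4,4'-di-tert-butyl-2,2'-bipyridine (3 mol%), B2pin2 (1.5 equiv), THF, 80 °C; then 30% H2O2, aq NaOH, 0 °C to rt
Reagents that add atoms: hydrogen peroxide OO
Why: Iridium-catalysed C–H borylation is sterically controlled and should take the only ring C–H without an ortho substituent (para to the chain, meta to both acetals), and oxidation of the C–B bond then gives the phenol, so the third phloroglucinol oxygen arrives already differentiated from the two acetal oxygens.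

Step 4
Reactants: 6 4-(3-hydroxy-3-methylbutyl)-3,5-bis(methoxymethoxy)phenol
Product: 7 2-bromo-4-(3-hydroxy-3-methylbutyl)-3,5-bis(methoxymethoxy)phenol
Conditions: NBS (1.0 equiv), CH2Cl2, −78 to 0 °C
Reagents that add atoms: N-bromosuccinimide O=C1CCC(=O)N1Br
Why: Electrophilic aromatic bromination goes ortho to the free OH because the para position carries the chain, the two ortho positions are equivalent by symmetry, and one equivalent at low temperature should stop at the monobromide.

Step 5
Reactants: 7 2-bromo-4-(3-hydroxy-3-methylbutyl)-3,5-bis(methoxymethoxy)phenol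
Product: 10 3,5-bis(methoxymethoxy)-4-[3-methyl-3-(trimethylsilyloxy)butyl]-2-(trimethylsilyl)phenyl trifluoromethanesulfonate (fragment A), via bis(trimethylsilyl) ether 8 (not isolated), via lithium 2-silylphenoxide 9 (not isolated)
Conditions: (Me3Si)2NH (3 equiv), Me3SiCl (5 mol%), THF, 65 °C, then evaporation; n-BuLi (1.1 equiv), THF, −78 °C, 30 min; PhNTf2 (1.2 equiv), −78 °C to rt
Reagents that add atoms: hexamethyldisilazane C[Si](C)(C)N[Si](C)(C)C; N-phenylbis(trifluoromethanesulfonimide) O=S(=O)(N(c1ccccc1)S(=O)(=O)C(F)(F)F)C(F)(F)F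
Why: Silylation of both hydroxyls, bromine–lithium exchange and retro-Brook rearrangement (1,3 oxygen-to-carbon silyl shift, driven by formation of the phenoxide) place silicon next to the oxygen that is then triflated, which gives the ortho-silylaryl triflate and leaves the tertiary alcohol capped as its trimethylsilyl ether without a separate step.

**Fragment B (ring B with the C2–C3–C4 unit)**

Step 6
Reactants: 3 1,3-bis(methoxymethoxy)-2-(3-methylbut-2-enyl)benzene
Product: 12 2,4-bis(methoxymethoxy)-3-(3-methylbut-2-enyl)benzaldehyde, via aryllithium 11 (not isolated)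
Conditions: n-BuLi (1.2 equiv), TMEDA (1.2 equiv), THF, −20 to 0 °C, 1 h; DMF (2 equiv), 0 °C to rt; aq NH4Cl
Reagents that add atoms: N,N-dimethylformamide CN(C)C=O
Why: A second directed ortho-metalation, now beside one acetal (the two open ortho positions are equivalent), is followed by formylation with DMF, and coordination of the base to the acetal oxygen should favour ring lithiation over removal of the benzylic–allylic proton.

Step 7
Reactants: 12 2,4-bis(methoxymethoxy)-3-(3-methylbut-2-enyl)benzaldehyde
Product: 13 ethyl (Z)-2-[2,4-bis(methoxymethoxy)-3-(3-methylbut-2-enyl)phenyl]-3-hydroxyprop-2-enoate (fragment B)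
Conditions: ethyl diazoacetate (1.3 equiv), HBF4·OEt2 (10 mol%), CH2Cl2, −78 °C, 2 h; Et3N quench at −78 °C
Reagents that add atoms: ethyl diazoacetate CCOC(=O)C=[N+]=[N-]
Why: Acid-catalysed aldehyde–diazoacetate homologation with 1,2-aryl shift: the diazo carbon adds to the protonated aldehyde, and the β-hydroxy diazonium ester loses N2 with migration of the electron-rich dialkoxyaryl group (favoured over the hydride shift of the Roskamp course), so the aldehyde carbon becomes the future C2 and ring B sits on the future C3; catalytic acid at −78 °C without a nucleophilic solvent should spare acetals and alkene, and the enol geometry is mobile.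

**Fragment union and end game**

Step 8
Reactants: 10 3,5-bis(methoxymethoxy)-4-[3-methyl-3-(trimethylsilyloxy)butyl]-2-(trimethylsilyl)phenyl trifluoromethanesulfonate; 13 ethyl (Z)-2-[2,4-bis(methoxymethoxy)-3-(3-methylbut-2-enyl)phenyl]-3-hydroxyprop-2-enoate
Product: 16 3-[2,4-bis(methoxymethoxy)-3-(3-methylbut-2-enyl)phenyl]-6-(3-hydroxy-3-methylbutyl)-5,7-bis(methoxymethoxy)-4H-chromen-4-one, via aryne 14 (not isolated), via ortho-caesioaryl enol ether 15 (not isolated)
Conditions: 10 (1.0 equiv), 13 (1.5 equiv), CsF (5 equiv), THF, 65 °C, 24 h (sealed tube); aqueous work-up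
Reagents that add atoms: none
Why: Proposed new method: fluoride should trigger 1,2-elimination of 10 to aryne 14, whose triple bond spans C4a–C8a of the future ring A, and the caesium Z-enolate of 13 should add through its enol oxygen to C8a, the aryne carbon remote from the acetal oxygen on C5 (the inductively withdrawing ortho oxygen makes the distal carbon the electrophilic one and stabilises the developing anion on C4a), which fixes the 6-alkyl pattern with C8 as the ring C–H. Aryl anion 15 should then be acylated by the cis ester through a six-membered transition state with loss of ethoxide, so ring C closes by an intermolecular O1–C8a addition followed by a 6-exo-trig C4–C4a acyl substitution, and the aryne takes up both neighbouring substituents in one operation. The closest known reaction type is the annulation of salicylate esters with arynes to xanthones (O-arylation, then capture of the ester by the aryl anion), together with aryne insertion into the C–O bond of unsaturated carboxylic acids on the way to chromanones and flavones; the 3-hydroxyacrylate is a salicylate without its benzo ring. The selectivity needed is O- over C-arylation of the ambident enolate, which the fully substituted α-carbon (ester, formyl carbon and the ortho-substituted ring B) and the chelated Z-enolate should secure, and protonation of 15 should be outrun by the intramolecular acyl transfer in aprotic THF. No stereocentre is formed, the prenyl alkene and the acetals are spectators, and the excess fluoride also cleaves the tertiary silyl ether.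

Step 9
Reactants: 16 3-[2,4-bis(methoxymethoxy)-3-(3-methylbut-2-enyl)phenyl]-6-(3-hydroxy-3-methylbutyl)-5,7-bis(methoxymethoxy)-4H-chromen-4-one
Product: 18 3-[2,4-dihydroxy-3-(3-methylbut-2-enyl)phenyl]-5,7-dihydroxy-6-(3-hydroxy-3-methylbutyl)-4H-chromen-4-one (target), via pentakis(trimethylsilyl) ether 17 (not isolated)
Conditions: Me3SiOTf (10 equiv), 2,2'-bipyridyl (15 equiv), MeCN, 0 °C to rt; then H2O, rt; aq NaHCO3
Reagents that add atoms: none
Why: Silyl triflate/2,2'-bipyridyl acetal exchange: the bipyridyl–silyl triflate complex activates each aryl methoxymethyl acetal, the aryl oxygen passes to silicon (17) while the methoxymethyl unit is held as a bipyridinium salt, and water then hydrolyses all O–Si bonds; the medium stays buffered by excess bipyridyl and holds no free protic acid, so neither the prenyl alkene nor the tertiary alcohol (transiently its silyl ether) should ionise, and the target is achiral.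

**Compound list**
1 | 1,3-bis(methoxymethoxy)benzene | COCOc1cccc(OCOC)c1 | starting material
2 | [2,6-bis(methoxymethoxy)phenyl]lithium (not isolated) | [Li]c1c(OCOC)cccc1OCOC | intermediate
3 | 1,3-bis(methoxymethoxy)-2-(3-methylbut-2-enyl)benzene | CC(C)=CCc1c(OCOC)cccc1OCOC | intermediate
4 | 4-[2,6-bis(methoxymethoxy)phenyl]-2-methylbutan-2-ol | CC(C)(O)CCc1c(OCOC)cccc1OCOC | intermediate
5 | 4-[2,6-bis(methoxymethoxy)-4-(4,4,5,5-tetramethyl-1,3,2-dioxaborolan-2-yl)phenyl]-2-methylbutan-2-ol (not isolated) | CC(C)(O)CCc1c(OCOC)cc(B2OC(C)(C)C(C)(C)O2)cc1OCOC | intermediate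
6 | 4-(3-hydroxy-3-methylbutyl)-3,5-bis(methoxymethoxy)phenol | CC(C)(O)CCc1c(OCOC)cc(O)cc1OCOC | intermediate
7 | 2-bromo-4-(3-hydroxy-3-methylbutyl)-3,5-bis(methoxymethoxy)phenol | CC(C)(O)CCc1c(OCOC)cc(O)c(Br)c1OCOC | intermediate
8 | {2-bromo-3,5-bis(methoxymethoxy)-4-[3-methyl-3-(trimethylsilyloxy)butyl]phenoxy}trimethylsilane (not isolated) | C[Si](C)(C)OC(C)(C)CCc1c(OCOC)cc(O[Si](C)(C)C)c(Br)c1OCOC | intermediate
9 | lithium 3,5-bis(methoxymethoxy)-4-[3-methyl-3-(trimethylsilyloxy)butyl]-2-(trimethylsilyl)phenoxide (not isolated) | C[Si](C)(C)OC(C)(C)CCc1c(OCOC)cc(O[Li])c([Si](C)(C)C)c1OCOC | intermediate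
10 | 3,5-bis(methoxymethoxy)-4-[3-methyl-3-(trimethylsilyloxy)butyl]-2-(trimethylsilyl)phenyl trifluoromethanesulfonate | C[Si](C)(C)OC(C)(C)CCc1c(OCOC)cc(OS(=O)(=O)C(F)(F)F)c([Si](C)(C)C)c1OCOC | intermediate
11 | [2,4-bis(methoxymethoxy)-3-(3-methylbut-2-enyl)phenyl]lithium (not isolated) | [Li]c1ccc(OCOC)c(CC=C(C)C)c1OCOC | intermediate
12 | 2,4-bis(methoxymethoxy)-3-(3-methylbut-2-enyl)benzaldehyde | CC(C)=CCc1c(OCOC)ccc(C=O)c1OCOC | intermediate
13 | ethyl (Z)-2-[2,4-bis(methoxymethoxy)-3-(3-methylbut-2-enyl)phenyl]-3-hydroxyprop-2-enoate (hydrogen-bonded enol, geometry mobile) | O/C=C(/c1ccc(OCOC)c(CC=C(C)C)c1OCOC)C(=O)OCC | intermediate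
14 | 3,5-bis(methoxymethoxy)-4-[3-methyl-3-(trimethylsilyloxy)butyl]benzyne, triple bond between the former C–Si and C–OTf carbons (not isolated) | C1#CC=C(OCOC)C(CCC(C)(C)O[Si](C)(C)C)=C1OCOC | intermediate
15 | ethyl (Z)-3-{2-caesio-3,5-bis(methoxymethoxy)-4-[3-methyl-3-(trimethylsilyloxy)butyl]phenoxy}-2-[2,4-bis(methoxymethoxy)-3-(3-methylbut-2-enyl)phenyl]prop-2-enoate (not isolated) | [Cs]c1c(O/C=C(/c2ccc(OCOC)c(CC=C(C)C)c2OCOC)C(=O)OCC)cc(OCOC)c(CCC(C)(C)O[Si](C)(C)C)c1OCOC | intermediate
16 | 3-[2,4-bis(methoxymethoxy)-3-(3-methylbut-2-enyl)phenyl]-6-(3-hydroxy-3-methylbutyl)-5,7-bis(methoxymethoxy)-4H-chromen-4-one | CC(C)=CCc1c(OCOC)ccc(-c2coc3cc(OCOC)c(CCC(C)(C)O)c(OCOC)c3c2=O)c1OCOC | intermediate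
17 | 3-[3-(3-methylbut-2-enyl)-2,4-bis(trimethylsilyloxy)phenyl]-6-[3-methyl-3-(trimethylsilyloxy)butyl]-5,7-bis(trimethylsilyloxy)-4H-chromen-4-one (not isolated) | CC(C)=CCc1c(O[Si](C)(C)C)ccc(-c2coc3cc(O[Si](C)(C)C)c(CCC(C)(C)O[Si](C)(C)C)c(O[Si](C)(C)C)c3c2=O)c1O[Si](C)(C)C | intermediate
18 | 3-[2,4-dihydroxy-3-(3-methylbut-2-enyl)phenyl]-5,7-dihydroxy-6-(3-hydroxy-3-methylbutyl)-4H-chromen-4-one (achiral) | CC(C)=CCc1c(O)ccc(-c2coc3cc(O)c(CCC(C)(C)O)c(O)c3c2=O)c1O | target

**Count and risks**
Total steps: 9. Longest linear sequence: 7 (steps 1–5, 8, 9).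

Steps most likely to fail:

1. Step 8 (proposed method). The ambident enolate may react through carbon (arylation of the α-carbon and insertion into the C–CHO bond), or the aryl anion may be protonated before acyl transfer. The fallback leaves the aryne out and uses known isoflavone chemistry; it sets out from 7 and 3 and comes back at 16. From 7, n-BuLi (3.2 equiv; both hydroxyls deprotonated, then bromine–lithium exchange) and N-methoxy-N-methylacetamide would give 1-[2-hydroxy-5-(3-hydroxy-3-methylbutyl)-4,6-bis(methoxymethoxy)phenyl]ethanone F1. DMF dimethyl acetal would turn it into the enaminone (E)-3-(dimethylamino)-1-[2-hydroxy-5-(3-hydroxy-3-methylbutyl)-4,6-bis(methoxymethoxy)phenyl]prop-2-en-1-one F2, and iodine would close this to 6-(3-hydroxy-3-methylbutyl)-3-iodo-5,7-bis(methoxymethoxy)-4H-chromen-4-one F3. Lithiation of 3 as in step 6 and B(OiPr)3 would give [2,4-bis(methoxymethoxy)-3-(3-methylbut-2-enyl)phenyl]boronic acid F4, and Suzuki–Miyaura coupling of the iodochromone with this boronic acid (Pd(dppf)Cl2, K2CO3, dioxane–H2O, 80 °C) would give 16.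

2. Step 7. A hydride shift may compete with the aryl shift, or the acid may remove an acetal or close the protonated prenyl group onto the neighbouring acetal oxygen. The fallback makes 13 under basic conditions only; it sets out from 3 and comes back at 13. Lithiation of 3 as in step 6 and quench with BrCF2CF2Br would give 1-bromo-2,4-bis(methoxymethoxy)-3-(3-methylbut-2-enyl)benzene F5. Palladium-catalysed coupling with the Reformatsky reagent BrZnCH2CO2Et (Pd(dba)2, P(t-Bu)3, THF) would give ethyl 2-[2,4-bis(methoxymethoxy)-3-(3-methylbut-2-enyl)phenyl]acetate F6, and Claisen formylation (NaH, HCO2Et, THF) would give 13.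

3. Step 5. The oxygen-to-carbon silyl migration may be incomplete, or the organolithium may attack elsewhere. The fallback installs silicon by carbamate-directed ortho-metalation, without the bromide; it sets out from 6 and comes back at 10. i-PrNCO with catalytic Et3N would give 4-(3-hydroxy-3-methylbutyl)-3,5-bis(methoxymethoxy)phenyl N-isopropylcarbamate F7. In situ N- and O-silylation (Me3SiOTf, TMEDA), n-BuLi/TMEDA at −78 °C and Me3SiCl would give 3,5-bis(methoxymethoxy)-4-[3-methyl-3-(trimethylsilyloxy)butyl]-2-(trimethylsilyl)phenyl N-isopropylcarbamate F8. DBU and Et2NH (MeCN, 40 °C) would cleave the carbamate to 3,5-bis(methoxymethoxy)-4-[3-methyl-3-(trimethylsilyloxy)butyl]-2-(trimethylsilyl)phenol F9, and PhNTf2 with K2CO3 would give 10.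

**Further compounds**
F1 | step 8 | 1-[2-hydroxy-5-(3-hydroxy-3-methylbutyl)-4,6-bis(methoxymethoxy)phenyl]ethanone | CC(=O)c1c(O)cc(OCOC)c(CCC(C)(C)O)c1OCOC
F2 | step 8 | (E)-3-(dimethylamino)-1-[2-hydroxy-5-(3-hydroxy-3-methylbutyl)-4,6-bis(methoxymethoxy)phenyl]prop-2-en-1-one | CN(C)/C=C/C(=O)c1c(O)cc(OCOC)c(CCC(C)(C)O)c1OCOC
F3 | step 8 | 6-(3-hydroxy-3-methylbutyl)-3-iodo-5,7-bis(methoxymethoxy)-4H-chromen-4-one | CC(C)(O)CCc1c(OCOC)cc2occ(I)c(=O)c2c1OCOC
F4 | step 8 | [2,4-bis(methoxymethoxy)-3-(3-methylbut-2-enyl)phenyl]boronic acid | CC(C)=CCc1c(OCOC)ccc(B(O)O)c1OCOC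
F5 | step 7 | 1-bromo-2,4-bis(methoxymethoxy)-3-(3-methylbut-2-enyl)benzene | CC(C)=CCc1c(OCOC)ccc(Br)c1OCOC
F6 | step 7 | ethyl 2-[2,4-bis(methoxymethoxy)-3-(3-methylbut-2-enyl)phenyl]acetate | CCOC(=O)Cc1ccc(OCOC)c(CC=C(C)C)c1OCOC
F7 | step 5 | 4-(3-hydroxy-3-methylbutyl)-3,5-bis(methoxymethoxy)phenyl N-isopropylcarbamate | CC(C)NC(=O)Oc1cc(OCOC)c(CCC(C)(C)O)c(OCOC)c1
F8 | step 5 | 3,5-bis(methoxymethoxy)-4-[3-methyl-3-(trimethylsilyloxy)butyl]-2-(trimethylsilyl)phenyl N-isopropylcarbamate | CC(C)NC(=O)Oc1cc(OCOC)c(CCC(C)(C)O[Si](C)(C)C)c(OCOC)c1[Si](C)(C)C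
F9 | step 5 | 3,5-bis(methoxymethoxy)-4-[3-methyl-3-(trimethylsilyloxy)butyl]-2-(trimethylsilyl)phenol | C[Si](C)(C)OC(C)(C)CCc1c(OCOC)cc(O)c([Si](C)(C)C)c1OCOC
A1 | direct plan | 2-(allyloxy)-4,6-bis(methoxymethoxy)-5-[3-methyl-3-(triethylsilyloxy)butyl]benzaldehyde | CC[Si](CC)(CC)OC(C)(C)CCc1c(OCOC)cc(OCC=C)c(C=O)c1OCOC
A2 | direct plan | allyl 2-[2,4-bis(methoxymethoxy)-3-(3-methylbut-2-enyl)phenyl]acetate | CC(C)=CCc1c(OCOC)ccc(CC(=O)OCC=C)c1OCOC
A3 | direct plan | allyl 3-{2-(allyloxy)-4,6-bis(methoxymethoxy)-5-[3-methyl-3-(triethylsilyloxy)butyl]phenyl}-2-[2,4-bis(methoxymethoxy)-3-(3-methylbut-2-enyl)phenyl]-3-hydroxypropanoate (racemic syn/anti mixture) | CC(C)=CCc1c(OCOC)ccc(C(C(=O)OCC=C)C(O)c2c(OCC=C)cc(OCOC)c(CCC(C)(C)O[Si](CC)(CC)CC)c2OCOC)c1OCOC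
A4 | direct plan | 1-{2-hydroxy-4,6-bis(methoxymethoxy)-5-[3-methyl-3-(triethylsilyloxy)butyl]phenyl}-2-[2,4-bis(methoxymethoxy)-3-(3-methylbut-2-enyl)phenyl]ethanone | CC(C)=CCc1c(OCOC)ccc(CC(=O)c2c(O)cc(OCOC)c(CCC(C)(C)O[Si](CC)(CC)CC)c2OCOC)c1OCOC
A5 | direct plan | 3-[2,4-bis(methoxymethoxy)-3-(3-methylbut-2-enyl)phenyl]-5,7-bis(methoxymethoxy)-6-[3-methyl-3-(triethylsilyloxy)butyl]-4H-chromen-4-one | CC(C)=CCc1c(OCOC)ccc(-c2coc3cc(OCOC)c(CCC(C)(C)O[Si](CC)(CC)CC)c(OCOC)c3c2=O)c1OCOC
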